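Both quinolinone units are opened at the amide bond N1–C2 and at the aryl–carbonyl bond C4–C4a. What remains of each is a C2–C3–C4 malonate hanging by C3 from a methine (C1 or C3) of the cyclohexane, ring C. Heating one (1S,3S)-bismalonate with two N-methylanilines therefore makes four bonds and both pyridone rings in one operation and touches no stereocentre. The precursor is a trans-1,3-bis(malonyl)cyclohexane with an isopropenyl group on the C2 methine and a methylidene at C5. Acid later turns these alkenes into the tertiary cations that the two enol oxygens capture, closing pyran ring A and bridged ring B.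

Key step: step 7

Remarks on the chemistry
- **Ring C numbering.** C1 bears the quinolinone of ring A, C2 the three-carbon side chain, C3 the quinolinone of ring B, and C5 the methyl/oxygen carbon. C4 and C6 are CH2.
- **Placement of functionality.**
  - In the target the ring A oxygen sits on the CMe2 carbon and C2 is a methine. The precursor therefore carries H on C2 and the unsaturation in the side chain, so protonation gives the side-chain tertiary cation directly.
  - An oxygen on C2 is avoided at the key step. It would lactonise onto a neighbouring malonate and dehydrate at 250 °C towards C1 or C3. On ionisation it would put a cation next to both benzylic C–H bonds (hydride shift, loss of configuration) or close a five-membered ether.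
- **Symmetry.** With C1 and C3 alike (S,S), the two ring branches at C2 are identical. C2 is therefore no stereocentre until the two quinolinones take different roles in the last step. The side chain is necessarily cis to one arm and trans to the other.
- **Assumption.** The quinidine-derived thiourea is taken to give the (3aR,7aR) lactone in step 3. If it favours the mirror image, the quinine-derived pseudoenantiomer is used and nothing else changes.

Step 1
Reactants: 1 4,4-dimethoxycyclohexa-2,5-dien-1-one; 2 prop-1-en-2-ylmagnesium bromide
Product: 4 4-hydroxy-4-(prop-1-en-2-yl)cyclohexa-2,5-dien-1-one, via ketal carbinol 3 (not isolated)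
Conditions: 2 (1.2 equiv), THF, −78 °C; then 10% aq AcOH, THF, 0 → 23 °C
Reagents that add atoms: water, O
Why: Grignard reagents add 1,2 to the free carbonyl of a quinone monoketal (the ketal masks the second carbonyl and blocks aromatisation), and dilute acid then unmasks the cross-conjugated dienone of the p-quinol; no stereocentre is formed.

Step 2
Reactants: 4 4-hydroxy-4-(prop-1-en-2-yl)cyclohexa-2,5-dien-1-one; 5 methyl 3-chloro-3-oxopropanoate
Product: 6 methyl 4-oxo-1-(prop-1-en-2-yl)cyclohexa-2,5-dien-1-yl propanedioate
Conditions: 5 (1.3 equiv), pyridine, CH2Cl2, −20 → 0 °C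
Reagents that add atoms: none
Why: O-acylation of the tertiary quinol by the acid chloride hangs the carbon acid on the C4 oxygen, and the weak base and low temperature should keep an uncatalysed, racemic ring closure from starting.

Step 3
Reactants: 6 methyl 4-oxo-1-(prop-1-en-2-yl)cyclohexa-2,5-dien-1-yl propanedioate
Product: 7 methyl (3aR,7aR)-2,5-dioxo-7a-(prop-1-en-2-yl)-2,3,3a,4,5,7a-hexahydro-1-benzofuran-3-carboxylate
Conditions: 9-amino(9-deoxy)epiquinidine 3,5-bis(trifluoromethyl)phenyl thiourea (10 mol %), toluene, −20 °C
Reagents that add atoms: none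
Why: Organocatalytic desymmetrising intramolecular Michael addition (5-exo-trig) of a carbon acid tethered through the C4 oxygen of a cyclohexadienone, in which the thiourea binds the dienone carbonyl, the quinuclidinium holds the malonate enolate and selects one of the two enantiotopic enone arms (sets C3a), the three-atom tether forces the cis ring fusion (makes C7a stereogenic), and C3 stays labile and is of no consequence.

Step 4
Reactants: 7 methyl (3aR,7aR)-2,5-dioxo-7a-(prop-1-en-2-yl)-2,3,3a,4,5,7a-hexahydro-1-benzofuran-3-carboxylate; 8 dimethyl malonate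
Product: 9 methyl (3aR,7R,7aS)-7-(1,3-dimethoxy-1,3-dioxopropan-2-yl)-2,5-dioxo-7a-(prop-1-en-2-yl)octahydro-1-benzofuran-3-carboxylate
Conditions: 8 (3 equiv), DBU (0.2 equiv), toluene, −20 → 0 °C, stopped at full conversion
Reagents that add atoms: none
Why: Base-catalysed Michael addition under kinetic control, in which the half-chair with the C3a–C3 bond equatorial and the C7a–O1 bond axial is attacked axially at C7, anti to the C–O bond and on the convex face of the cis-fused bicycle, so the new malonate should end trans to the C3a branch (sets C7).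

Step 5
Reactants: 9 methyl (3aR,7R,7aS)-7-(1,3-dimethoxy-1,3-dioxopropan-2-yl)-2,5-dioxo-7a-(prop-1-en-2-yl)octahydro-1-benzofuran-3-carboxylate
Product: 11 tetramethyl 2,2'-[(1S,3S)-5-oxo-2-(prop-1-en-2-yl)cyclohexane-1,3-diyl]dipropanedioate, via mono-acid 10 (not isolated)
Conditions: Pd(OAc)2 (5 mol %), P(n-Bu)3 (20 mol %), HCO2H, Et3N, THF, 23 → 45 °C; crude acid: MeI, KHCO3, DMF, 23 °C
Reagents that add atoms: iodomethane, CI
Why: Tsuji-type palladium-catalysed formate hydrogenolysis of a tertiary allylic carboxylate, in which zerovalent palladium ionises the allylic lactone C–O bond, the formate complex loses CO2 and passes hydride to the more substituted allyl terminus to leave the 1,1-disubstituted alkene, and O-methylation of the freed carboxylate with a base too weak to touch the malonate C–H makes the two ring branches identical, so the face of hydride delivery at C2 does not matter.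

Step 6
Reactants: 11 tetramethyl 2,2'-[(1S,3S)-5-oxo-2-(prop-1-en-2-yl)cyclohexane-1,3-diyl]dipropanedioate
Product: 12 tetramethyl 2,2'-[(1S,3S)-5-methylidene-2-(prop-1-en-2-yl)cyclohexane-1,3-diyl]dipropanedioate
Conditions: Zn, CH2Br2, TiCl4 (excess reagent), THF–CH2Cl2, 0 → 23 °C
Reagents that add atoms: dibromomethane, BrCBr
Why: Lombardo–Takai methylenation with a non-basic gem-dimetallic reagent takes a ketone ahead of esters and does not enolise it, so the two β-malonyl groups are not expelled as they could be under a basic ylide that the acidic malonate C–H bonds would also quench.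

Step 7
Reactants: 12 tetramethyl 2,2'-[(1S,3S)-5-methylidene-2-(prop-1-en-2-yl)cyclohexane-1,3-diyl]dipropanedioate; 13 N-methylaniline (two equivalents incorporated)
Product: 15 3,3'-[(1S,3S)-5-methylidene-2-(prop-1-en-2-yl)cyclohexane-1,3-diyl]bis(4-hydroxy-1-methylquinolin-2(1H)-one), via bis(ester anilide) 14 (not isolated)
Conditions: 13 (8 equiv), Ph2O, Ar, 190 → 250 °C, MeOH let off through a short air condenser
Reagents that add atoms: none
Why: Each malonate is first aminolysed by 13, directly or through the carbomethoxyketene that methyl malonates give by loss of methanol above about 200 °C, which forms N1–C2 and the bis(ester anilide) 14. The remaining ester of each arm then loses methanol and acylates the ortho carbon of its own N-aryl ring (C4–C4a), a six-membered closure that is 6-exo-trig at the ester carbonyl or, through the acylketene, a 6π-type closure, and enolisation gives the 4-hydroxyquinolin-2-one; both pyridone rings close in this same mode. The closest known reaction is the thermal cyclocondensation of monoalkylmalonic esters with N-alkylanilines to 3-alkyl-4-hydroxyquinolin-2-ones, which here simply runs twice in one molecule. No stereocentre is created: the two labile malonate CH centres become sp2 C3 atoms, C2 of ring C stays non-stereogenic, and C1 and C3 are carried through. The step needs each arm to pair with one aniline (an open dianilide formed with excess amine can revert through the same ketene, and the ortho acylation is intramolecular) and needs C1 and C3 to hold, which the substrate secures because no ring carbonyl is left to start a retro-Michael loss of malonate and neither C–H is acidic. The two 1,1-disubstituted alkenes meet only a neutral, amine-buffered medium with no hydroxyl group to lactonise or dehydrate, and any early O–C closure by the acidic enols lies on the way to the target.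

Step 8
Reactants: 15 3,3'-[(1S,3S)-5-methylidene-2-(prop-1-en-2-yl)cyclohexane-1,3-diyl]bis(4-hydroxy-1-methylquinolin-2(1H)-one)
Product: 17 CNP0229685.8 (target), via ring-B ether 16 (not isolated)
Conditions: CF3CO2H–CH2Cl2 (1:1), 0 → 40 °C, held until the isomer composition no longer changes
Reagents that add atoms: none
Why: Acid-catalysed intramolecular Markovnikov hydroalkoxylation (as in the closure of 3-prenyl-4-hydroxyquinolinones to dihydropyranoquinolinones and of cannabidiol-type terpenyl phenols) protonates both alkenes to the C5 and side-chain tertiary cations, the axial quinolinone that is cis to the side chain can alone reach C5 and sets it (ring B), the equatorial trans quinolinone closes the trans-fused ring A and thereby fixes C2, and reversible C–O ionisation in CF3CO2H should drain the alternative cis-fused/bridged pairing (axial CMe2) and any closure through the lactam oxygen into the less strained target.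

Compound list
1 | 4,4-dimethoxycyclohexa-2,5-dien-1-one | COC1(OC)C=CC(=O)C=C1 | starting material
2 | prop-1-en-2-ylmagnesium bromide | CC(=C)[Mg]Br | starting material
3 | 4,4-dimethoxy-1-(prop-1-en-2-yl)cyclohexa-2,5-dien-1-ol | COC1(OC)C=CC(O)(C(C)=C)C=C1 | intermediate
4 | 4-hydroxy-4-(prop-1-en-2-yl)cyclohexa-2,5-dien-1-one | CC(=C)C1(O)C=CC(=O)C=C1 | intermediate
5 | methyl 3-chloro-3-oxopropanoate | COC(=O)CC(=O)Cl | starting material
6 | methyl 4-oxo-1-(prop-1-en-2-yl)cyclohexa-2,5-dien-1-yl propanedioate | COC(=O)CC(=O)OC1(C(C)=C)C=CC(=O)C=C1 | intermediate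
7 | methyl (3aR,7aR)-2,5-dioxo-7a-(prop-1-en-2-yl)-2,3,3a,4,5,7a-hexahydro-1-benzofuran-3-carboxylate (cis-fused; C3 labile, left open) | COC(=O)C1C(=O)O[C@]2(C(C)=C)C=CC(=O)C[C@H]12 | intermediate
8 | dimethyl malonate | COC(=O)CC(=O)OC | starting material
9 | methyl (3aR,7R,7aS)-7-(1,3-dimethoxy-1,3-dioxopropan-2-yl)-2,5-dioxo-7a-(prop-1-en-2-yl)octahydro-1-benzofuran-3-carboxylate (C7 malonate anti to O1, trans to the C3a branch) | COC(=O)C1C(=O)O[C@]2(C(C)=C)[C@@H](C(C(=O)OC)C(=O)OC)CC(=O)C[C@H]12 | intermediate
10 | mono-acid: 11 with one CO2H in place of CO2Me on the arm that came from the lactone; H on C2 on the face opposite to the departed oxygen | O=C1C[C@H](C(C(=O)O)C(=O)OC)[C@H](C(C)=C)[C@@H](C(C(=O)OC)C(=O)OC)C1 | intermediate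
11 | tetramethyl 2,2'-[(1S,3S)-5-oxo-2-(prop-1-en-2-yl)cyclohexane-1,3-diyl]dipropanedioate | O=C1C[C@H](C(C(=O)OC)C(=O)OC)C(C(C)=C)[C@@H](C(C(=O)OC)C(=O)OC)C1 | intermediate
12 | tetramethyl 2,2'-[(1S,3S)-5-methylidene-2-(prop-1-en-2-yl)cyclohexane-1,3-diyl]dipropanedioate | C=C1C[C@H](C(C(=O)OC)C(=O)OC)C(C(C)=C)[C@@H](C(C(=O)OC)C(=O)OC)C1 | intermediate
13 | N-methylaniline | CNc1ccccc1 | starting material
14 | dimethyl 2,2'-[(1S,3S)-5-methylidene-2-(prop-1-en-2-yl)cyclohexane-1,3-diyl]bis{3-[methyl(phenyl)amino]-3-oxopropanoate} (malonyl CH centres labile) | C=C1C[C@H](C(C(=O)OC)C(=O)N(C)c2ccccc2)C(C(C)=C)[C@@H](C(C(=O)OC)C(=O)N(C)c2ccccc2)C1 | intermediate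
15 | 3,3'-[(1S,3S)-5-methylidene-2-(prop-1-en-2-yl)cyclohexane-1,3-diyl]bis(4-hydroxy-1-methylquinolin-2(1H)-one) | C=C1C[C@H](c2c(O)c3ccccc3n(C)c2=O)C(C(C)=C)[C@@H](c2c(O)c3ccccc3n(C)c2=O)C1 | intermediate
16 | ring-B ether: 15 with O4 of the C3 quinolinone bonded to C5 (2-oxabicyclo[3.3.1]nonane, C5 methyl on the other face); isopropenyl (cis to the bridged quinolinone) and the C1 hydroxyquinolinone still free | C=C(C)[C@@H]1[C@@H](c2c(O)c3ccccc3n(C)c2=O)C[C@@]2(C)C[C@@H]1c1c(c3ccccc3n(C)c1=O)O2 | intermediate
17 | CNP0229685.8: ring C with C1 and C3 both S; ring A a trans-fused 2,2-dimethyldihydropyrano[3,2-c]quinolin-5-one (O on CMe2, H-1 and H-2 anti); ring B the C3 quinolinone bridged through O4 to C5 on the same face, C5 methyl opposite; CMe2 on C2 cis to the C3 quinolinone | Cn1c(=O)c2c(c3ccccc31)OC(C)(C)[C@@H]1[C@@H]2C[C@@]2(C)C[C@@H]1c1c(c3ccccc3n(C)c1=O)O2 | target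

Total step count: 8. Longest linear sequence: 8 steps (1 to 17).

Steps most likely to fail

1. **Step 7.**
   - What may go wrong: the second ring closure may stall at open or half-cyclised anilides on these hindered secondary-alkyl arms; traces of water may strip ester groups by dealkoxycarbonylation; the alkenes may migrate or oligomerise during long heating.
   - Fallback: it sets out from 12 and returns at 15, and builds each pyridone from the C3–C4 and N1–C2 bonds at or below room temperature.
   - A double Krapcho dealkoxycarbonylation (LiCl, wet DMSO, 150 °C) gives dimethyl 2,2'-[(1R,3R)-5-methylidene-2-(prop-1-en-2-yl)cyclohexane-1,3-diyl]diacetate F1.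
   - Its bis(lithium enolate) (LiN(iPr)2, THF, −78 °C) is C-acylated by 1-methyl-2H-3,1-benzoxazine-2,4(1H)-dione (N-methylisatoic anhydride). This opens with loss of CO2 to the bis[2-(methylamino)benzoyl]acetate, dimethyl 2,2'-[(1S,3S)-5-methylidene-2-(prop-1-en-2-yl)cyclohexane-1,3-diyl]bis{3-[2-(methylamino)phenyl]-3-oxopropanoate} F2.
   - F2 lactamises on warming to 15.

2. **Step 5.**
   - What may go wrong: ionisation at the congested C7a may be slow; hydride may be passed to the CH2 terminus; β-hydride loss to a diene would erase C1 or C3.
   - Fallback: it sets out from 9 and returns at 12, and replaces inner-sphere hydride delivery by electron transfer.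
   - Ozonolysis of the only alkene (O3, CH2Cl2–MeOH, −78 °C; Me2S) gives the α-acyloxy ketone methyl (3aR,7R,7aS)-7a-acetyl-7-(1,3-dimethoxy-1,3-dioxopropan-2-yl)-2,5-dioxooctahydro-1-benzofuran-3-carboxylate F3.
   - SmI2 (THF–MeOH, −78 °C) cleaves the C–O bond α to the acetyl group to the 4-acetyl keto acid F4.
   - MeI/KHCO3 gives tetramethyl 2,2'-[(1S,3S)-2-acetyl-5-oxocyclohexane-1,3-diyl]dipropanedioate F5.
   - An excess of the Zn/CH2Br2/TiCl4 reagent methylenates both ketones of F5 to 12.

3. **Step 4.**
   - What may go wrong: facial selectivity may be poor next to the quaternary C7a; reversible addition may drift slowly towards the all-equatorial cis arrangement of the two arms.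
   - Fallback: it sets out from 7 and returns at 9, and traps the kinetic adduct irreversibly.
   - A Michael-initiated ring closure with dimethyl bromomalonate (K2CO3, MeCN, 0 °C) gives the cyclopropane in which C6–C7 of 7 is spanned by C(CO2Me)2 on the face anti to O1, F6.
   - SmI2 (THF–MeOH, −78 °C) then opens the cyclopropyl ketone at the C6–C(CO2Me)2 bond, the one that releases the malonyl radical, to give 9.

Further compounds
F1 | step 7 | dimethyl 2,2'-[(1R,3R)-5-methylidene-2-(prop-1-en-2-yl)cyclohexane-1,3-diyl]diacetate | C=C1C[C@H](CC(=O)OC)C(C(C)=C)[C@@H](CC(=O)OC)C1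
F2 | step 7 | dimethyl 2,2'-[(1S,3S)-5-methylidene-2-(prop-1-en-2-yl)cyclohexane-1,3-diyl]bis{3-[2-(methylamino)phenyl]-3-oxopropanoate} | C=C1C[C@H](C(C(=O)OC)C(=O)c2ccccc2NC)C(C(C)=C)[C@@H](C(C(=O)OC)C(=O)c2ccccc2NC)C1
F3 | step 5 | methyl (3aR,7R,7aS)-7a-acetyl-7-(1,3-dimethoxy-1,3-dioxopropan-2-yl)-2,5-dioxooctahydro-1-benzofuran-3-carboxylate | COC(=O)C1C(=O)O[C@]2(C(C)=O)[C@@H](C(C(=O)OC)C(=O)OC)CC(=O)C[C@H]12
F4 | step 5 | 4-acetyl keto acid: F5 with one CO2H in place of CO2Me (C2 epimerisable) | O=C1C[C@H](C(C(=O)O)C(=O)OC)C(C(C)=O)[C@@H](C(C(=O)OC)C(=O)OC)C1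
F5 | step 5 | tetramethyl 2,2'-[(1S,3S)-2-acetyl-5-oxocyclohexane-1,3-diyl]dipropanedioate | O=C1C[C@H](C(C(=O)OC)C(=O)OC)C(C(C)=O)[C@@H](C(C(=O)OC)C(=O)OC)C1
F6 | step 4 | cyclopropane from 7: C6–C7 spanned by C(CO2Me)2 on the face anti to O1 | COC(=O)C1C(=O)O[C@]2(C(C)=C)[C@@H]3[C@@H](C3(C(=O)OC)C(=O)OC)C(=O)C[C@H]12
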